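**Retrosynthetic overview**
1. The ten-membered ring is closed last, by ring-closing metathesis at the Z-trisubstituted C1=C10 alkene of an acyclic butenolide.
2. The butenolide C6–O bond, the C3–O propanoate and both stereocentres come from one enantioselective palladium-catalysed 1,4-propanoyloxy-lactonisation of an achiral (2Z,4E,6E)-trienoic acid (key C–O step).
3. The trienoic acid comes from Horner–Wadsworth–Emmons olefination of a γ-hydroxybutenolide (a masked (Z)-4-oxo-2-enoic acid) with an allylic phosphonate.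
4. The butenolide core comes from but-2-yne-1,4-diol, a homoallyl Grignard reagent and CO2; the phosphonate comes from 2-methyl-2-vinyloxirane and vinylmagnesium bromide.
5. Ring order: butenolide (made in step 1, opened in step 5, re-closed enantioselectively in step 6), then the carbocycle (step 8).

Assumption: positions are given in germacrane numbering (C3 carries the propanoate, C6 the lactone oxygen, C13 the acetate; the target is 3S,6R,1(10)Z,4E), and because the sense of induction of the new catalyst in step 6 cannot be predicted, the ligand antipode that gives (3S,6R) is the one used.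

**Step 1**
Reactants: 1 but-2-yne-1,4-diol; 2 4-bromo-2-methylbut-1-ene
Product: 6 3-(hydroxymethyl)-4-(3-methylbut-3-en-1-yl)furan-2(5H)-one, via homoallyl Grignard reagent 3 (not isolated), via alkenylmagnesium adduct 4 (not isolated), via magnesium carboxylate 5 (not isolated)
Conditions: 2 (4 equiv), Mg, THF, 40 °C; then 1, CuI (10 mol%), THF–toluene, 65 °C, 16 h; CO2 (1 atm), 0 °C; 2 M HCl, 23 °C
Reagents that add atoms: carbon dioxide, O=C=O
Why: Copper-catalysed, alkoxide-directed anti-carbomagnesiation of the alkyne (Duboudin–Fallis carbometalation) places the alkyl group and magnesium trans, so the carboxyl group from CO2 lies cis to one CH2OH and lactonises on acidification; no stereocentre is formed.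

**Step 2**
Reactants: 6 3-(hydroxymethyl)-4-(3-methylbut-3-en-1-yl)furan-2(5H)-one
Product: 9 5-hydroxy-4-(3-methylbut-3-en-1-yl)-3-({[tri(propan-2-yl)silyl]oxy}methyl)furan-2(5H)-one, via bis-silyl furan 7 (not isolated), via silyl oxoenoate 8 (not isolated)
Conditions: i-Pr3SiOTf (2.2 equiv), Et3N, CH2Cl2, 0 °C; evaporate, pentane, filter; dimethyldioxirane (1.05 equiv), acetone, −78 °C; 0.1 M HCl, THF, 0 °C
Reagents that add atoms: triisopropylsilyl trifluoromethanesulfonate, CC(C)[Si](C(C)C)(C(C)C)OS(=O)(=O)C(F)(F)F; dimethyldioxirane, CC1(C)OO1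
Why: O-silylation gives the 2-silyloxyfuran (the alcohol is silylated as well), whose C5 is oxidised by the dioxirane far faster than the isolated 1,1-disubstituted alkene (Boukouvalas-type silyloxyfuran oxidation to a (Z)-4-oxo-2-enoate), and mild hydrolysis of the silyl ester closes the γ-hydroxybutenolide; the hemiacetal carbon forms as a 1:1 mixture, which does not matter because it becomes sp2 in step 5.

**Step 3**
Reactants: 10 2-methyl-2-vinyloxirane (racemic); 11 vinylmagnesium bromide
Product: 12 (2E)-2-methylhexa-2,5-dien-1-ol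
Conditions: CH2=CHMgBr (1.3 equiv), CuI (5 mol%), THF, −40 → 0 °C; cold 1 M HCl
Reagents that add atoms: none
Why: Copper-catalysed SN2′ opening of the vinyl oxirane at the terminal vinyl carbon gives the E-trisubstituted allylic alcohol (about 9:1 E:Z expected, minor isomer removed on silver-nitrate-doped silica); the stereocentre of 10 is destroyed and none is formed.

**Step 4**
Reactants: 12 (2E)-2-methylhexa-2,5-dien-1-ol
Product: 14 diethyl [(2E)-2-methylhexa-2,5-dien-1-yl]phosphonate, via allylic bromide 13 (not isolated)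
Conditions: PBr3 (0.4 equiv), Et2O, −10 °C; ice-water wash, concentrate; P(OEt)3 (1.5 equiv), neat, 110 °C
Reagents that add atoms: triethyl phosphite, CCOP(OCC)OCC
Why: SN2 bromination of the primary allylic alcohol followed by Michaelis–Arbuzov reaction at the primary allylic carbon; the E alkene is retained and no stereocentre is formed.

**Step 5**
Reactants: 9 5-hydroxy-4-(3-methylbut-3-en-1-yl)-3-({[tri(propan-2-yl)silyl]oxy}methyl)furan-2(5H)-one; 14 diethyl [(2E)-2-methylhexa-2,5-dien-1-yl]phosphonate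
Product: 18 (2Z,4E,6E)-2-(hydroxymethyl)-6-methyl-3-(3-methylbut-3-en-1-yl)deca-2,4,6,9-tetraenoic acid, via lithiated phosphonate 15 (not isolated), via lithium oxoenoate 16 (not isolated), via lithium silyloxy tetraenoate 17 (not isolated)
Conditions: 14 (1.2 equiv), n-BuLi (1.2 equiv), THF–DMPU, −78 °C; add 9 pretreated with LiN(SiMe3)2 (1.0 equiv), THF, −78 °C; −78 → 23 °C; n-Bu4NF (3 equiv), 23 °C; 1 M HCl to pH 3
Reagents that add atoms: none
Why: Base opens the pseudo-acid 9 to the (Z)-4-oxo-2-enoate 16, Horner–Wadsworth–Emmons olefination with the lithiated allylic phosphonate forms the new 4E alkene (2Z and 6E are carried over from 9 and 14), and fluoride removes the silyl ether; no stereocentre is formed.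

**Step 6**
Reactants: 18 (2Z,4E,6E)-2-(hydroxymethyl)-6-methyl-3-(3-methylbut-3-en-1-yl)deca-2,4,6,9-tetraenoic acid
Product: 19 (1E,3S)-1-[(2R)-4-(hydroxymethyl)-3-(3-methylbut-3-en-1-yl)-5-oxo-2,5-dihydrofuran-2-yl]-2-methylhexa-1,5-dien-3-yl propanoate
Conditions: Pd(O2CEt)2 (5 mol%), chiral sulfoxide–oxazoline ligand L* [(4S)-4-tert-butyl-2-{2-[(S)-(4-methylphenyl)sulfinyl]phenyl}-4,5-dihydro-1,3-oxazole or its mirror image] (6 mol%), 2,6-dimethyl-1,4-benzoquinone (1.3 equiv), EtCO2H (10 equiv), acetone, 20 °C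
Reagents that add atoms: propanoic acid, CCC(=O)O
Why: Proposed new method: an enantioselective divalent-palladium-catalysed 1,4-acyloxy-lactonisation of an acyclic conjugated dienoic acid, in which the ligated palladium binds the electron-rich C3=C4–C5=C6 diene rather than the isolated terminal alkenes, the cis-carboxylate adds to C6 anti to the metal (5-exo) to close the butenolide and leave a syn,syn η3-allyl over C3–C5, the bidentate ligand blocks inner-sphere delivery so propanoate attacks C3 from outside (the allyl terminus remote from the electron-withdrawing lactone oxygen), and the quinone returns zerovalent palladium to the divalent state; two anti additions across the E,E-diene give the E alkene and the 3S*,6R* relative configuration, the chiral ligand selects the diene face and hence (3S,6R), so the lactone C–O bond, the propanoate C–O bond and both stereocentres are set here; the closest known chemistry is the racemic palladium/benzoquinone 1,4-diacyloxylation and 1,4-oxylactonisation of conjugated dienes (Bäckvall type) and sulfoxide–oxazoline/palladium enantioselective allylic C–H oxidation, where a C–O bond forms on an η3-allyl.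

**Step 7**
Reactants: 19 (1E,3S)-1-[(2R)-4-(hydroxymethyl)-3-(3-methylbut-3-en-1-yl)-5-oxo-2,5-dihydrofuran-2-yl]-2-methylhexa-1,5-dien-3-yl propanoate
Product: 20 (1E,3S)-1-[(2R)-4-(acetyloxymethyl)-3-(3-methylbut-3-en-1-yl)-5-oxo-2,5-dihydrofuran-2-yl]-2-methylhexa-1,5-dien-3-yl propanoate
Conditions: Ac2O (1.5 equiv), pyridine, DMAP (5 mol%), CH2Cl2, 0 °C
Reagents that add atoms: acetic anhydride, CC(=O)OC(C)=O
Why: Acylation of the only free (primary) hydroxyl group under weakly basic conditions at 0 °C, which leave the acidic γ-proton of the butenolide and the allylic propanoate untouched (a strong base would eliminate propanoate through the furanolate); stereocentres unchanged.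

**Step 8**
Reactants: 20 (1E,3S)-1-[(2R)-4-(acetyloxymethyl)-3-(3-methylbut-3-en-1-yl)-5-oxo-2,5-dihydrofuran-2-yl]-2-methylhexa-1,5-dien-3-yl propanoate
Product: 21 (3S,6R)-13-acetoxy-3-(propanoyloxy)germacra-1(10)Z,4E,7(11)-trien-12,6-olide
Conditions: second-generation Hoveyda–Grubbs catalyst RuCl2(H2IMes)(=CH-C6H4-2-Oi-Pr) (2 × 5 mol%), 1,4-benzoquinone (10 mol%), toluene (1 mM), 80 °C, argon sparge
Reagents that add atoms: none
Why: Ring-closing olefin metathesis between the monosubstituted and the 1,1-disubstituted terminal alkenes with loss of ethene; the catalyst initiates at the vinyl group, the internal tri- and tetrasubstituted alkenes are inert, and the new trisubstituted alkene is expected Z because the ring-cis olefin is the less strained geometry in a ten-membered ring that already holds one E alkene; both stereocentres are remote and unchanged.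

**Compound list**
1 | but-2-yne-1,4-diol | OCC#CCO | starting material
2 | 4-bromo-2-methylbut-1-ene | C=C(C)CCBr | starting material
3 | (3-methylbut-3-en-1-yl)magnesium bromide | C=C(C)CC[Mg]Br | intermediate
4 | bromo{(2Z)-1,4-bis[(bromomagnesio)oxy]-3-(3-methylbut-3-en-1-yl)but-2-en-2-yl}magnesium | C=C(C)CC/C(CO[Mg]Br)=C(/[Mg]Br)CO[Mg]Br | intermediate
5 | tris(bromomagnesium) salt of (2Z)-4-hydroxy-2-(hydroxymethyl)-3-(3-methylbut-3-en-1-yl)but-2-enoic acid | C=C(C)CC/C(CO[Mg]Br)=C(/C(=O)O[Mg]Br)CO[Mg]Br | intermediate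
6 | 3-(hydroxymethyl)-4-(3-methylbut-3-en-1-yl)furan-2(5H)-one | C=C(C)CCC1=C(CO)C(=O)OC1 | intermediate
7 | triisopropyl{[4-(3-methylbut-3-en-1-yl)-2-(triisopropylsilyloxy)furan-3-yl]methoxy}silane | C=C(C)CCc1coc(O[Si](C(C)C)(C(C)C)C(C)C)c1CO[Si](C(C)C)(C(C)C)C(C)C | intermediate
8 | triisopropylsilyl (2Z)-3-formyl-6-methyl-2-[(triisopropylsilyloxy)methyl]hepta-2,6-dienoate | C=C(C)CC/C(C=O)=C(\CO[Si](C(C)C)(C(C)C)C(C)C)C(=O)O[Si](C(C)C)(C(C)C)C(C)C | intermediate
9 | 5-hydroxy-4-(3-methylbut-3-en-1-yl)-3-({[tri(propan-2-yl)silyl]oxy}methyl)furan-2(5H)-one (both hemiacetal epimers) | C=C(C)CCC1=C(CO[Si](C(C)C)(C(C)C)C(C)C)C(=O)OC1O | intermediate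
10 | 2-methyl-2-vinyloxirane (racemic) | CC1(C=C)CO1 | starting material
11 | vinylmagnesium bromide | C=C[Mg]Br | starting material
12 | (2E)-2-methylhexa-2,5-dien-1-ol | C=CC/C=C(\C)CO | intermediate
13 | (2E)-1-bromo-2-methylhexa-2,5-diene | C=CC/C=C(\C)CBr | intermediate
14 | diethyl [(2E)-2-methylhexa-2,5-dien-1-yl]phosphonate | C=CC/C=C(\C)CP(=O)(OCC)OCC | intermediate
15 | lithium salt of the C1 carbanion of 14 | [Li+].C=CC/C=C(\C)[CH-]P(=O)(OCC)OCC | intermediate
16 | lithium (2Z)-3-formyl-6-methyl-2-[(triisopropylsilyloxy)methyl]hepta-2,6-dienoate | [Li+].[O-]C(=O)/C(CO[Si](C(C)C)(C(C)C)C(C)C)=C(\C=O)CCC(C)=C | intermediate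
17 | lithium (2Z,4E,6E)-6-methyl-3-(3-methylbut-3-en-1-yl)-2-[(triisopropylsilyloxy)methyl]deca-2,4,6,9-tetraenoate | [Li+].[O-]C(=O)/C(CO[Si](C(C)C)(C(C)C)C(C)C)=C(CCC(C)=C)\C=C\C(C)=C\CC=C | intermediate
18 | (2Z,4E,6E)-2-(hydroxymethyl)-6-methyl-3-(3-methylbut-3-en-1-yl)deca-2,4,6,9-tetraenoic acid | OC(=O)/C(CO)=C(CCC(C)=C)\C=C\C(C)=C\CC=C | intermediate
19 | (1E,3S)-1-[(2R)-4-(hydroxymethyl)-3-(3-methylbut-3-en-1-yl)-5-oxo-2,5-dihydrofuran-2-yl]-2-methylhexa-1,5-dien-3-yl propanoate | CCC(=O)O[C@@H](CC=C)/C(C)=C/[C@H]1OC(=O)C(CO)=C1CCC(C)=C | intermediate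
20 | (1E,3S)-1-[(2R)-4-(acetyloxymethyl)-3-(3-methylbut-3-en-1-yl)-5-oxo-2,5-dihydrofuran-2-yl]-2-methylhexa-1,5-dien-3-yl propanoate | CCC(=O)O[C@@H](CC=C)/C(C)=C/[C@H]1OC(=O)C(COC(C)=O)=C1CCC(C)=C | intermediate
21 | (3S,6R)-13-acetoxy-3-(propanoyloxy)germacra-1(10)Z,4E,7(11)-trien-12,6-olide (ten-membered carbocycle fused at C6–C7 to the butenolide) | CCC(=O)O[C@H]1C/C=C(/C)CCC2=C(COC(C)=O)C(=O)O[C@@H]2/C=C/1C | target

**Step count**
Total: 8 steps. Longest linear sequence: 6 steps (1, 2, 5, 6, 7, 8); steps 3 and 4 make the phosphonate branch.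

**Three steps most likely to fail**

Step 6 (the proposed new reaction). The risks are low enantioselectivity, 1,2- instead of 1,4-addition, and palladium-mediated oxidation or isomerisation at the two terminal alkenes and the skipped diene. The fallback uses known chemistry only, sets out from 17 and comes back at 19. The olefination mixture of step 5 is acidified without fluoride, which keeps the silyl ether and gives (2Z,4E,6E)-6-methyl-3-(3-methylbut-3-en-1-yl)-2-[(triisopropylsilyloxy)methyl]deca-2,4,6,9-tetraenoic acid F1. Shi epoxidation (the enantiomer of the fructose-derived ketone that delivers the 2S,3S-oxirane, KHSO5, K2CO3 buffer pH 10.5, MeCN–dimethoxymethane–water, 0 °C) oxidises the distal, most electron-rich trisubstituted alkene and gives (2Z,4E)-3-(3-methylbut-3-en-1-yl)-5-[(2S,3S)-2-methyl-3-(prop-2-en-1-yl)oxiran-2-yl]-2-[(triisopropylsilyloxy)methyl]penta-2,4-dienoic acid F2, used crude. The zerovalent palladium complex Pd(PPh3)4 (5 mol%, THF, 0 °C) ionises the vinyl oxirane with inversion and the cis-carboxylate closes on C6 with a second inversion (net retention, 1,4-transfer of chirality), giving (5R)-5-[(1E,3S)-3-hydroxy-2-methylhexa-1,5-dien-1-yl]-4-(3-methylbut-3-en-1-yl)-3-[(triisopropylsilyloxy)methyl]furan-2(5H)-one F3. Propanoic anhydride, pyridine and DMAP give (1E,3S)-2-methyl-1-[(2R)-3-(3-methylbut-3-en-1-yl)-5-oxo-4-[(triisopropylsilyloxy)methyl]-2,5-dihydrofuran-2-yl]hexa-1,5-dien-3-yl propanoate F4, and HF·pyridine in THF removes the silyl ether to give 19.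

Step 8 (ring-closing metathesis). The risks are oligomers instead of the strained ten-membered ring, the E isomer, and slow closure because the homoallylic propanoate carbonyl can chelate the ruthenium carbene. The fallback moves the ring closure ahead of both acylations; it sets out from 18 and comes back at 21. Step 6 is run with CF3CO2H/LiO2CCF3 in place of propanoic acid, giving (1E,3S)-1-[(2R)-4-(hydroxymethyl)-3-(3-methylbut-3-en-1-yl)-5-oxo-2,5-dihydrofuran-2-yl]-2-methylhexa-1,5-dien-3-yl trifluoroacetate F5, which is not isolated but hydrolysed during NaHCO3/MeOH work-up to (5R)-5-[(1E,3S)-3-hydroxy-2-methylhexa-1,5-dien-1-yl]-3-(hydroxymethyl)-4-(3-methylbut-3-en-1-yl)furan-2(5H)-one F6. Ring-closing metathesis of this ester-free diol (same catalyst, toluene, 1 mM, 80 °C) gives (3S,6R)-3,13-dihydroxygermacra-1(10)Z,4E,7(11)-trien-12,6-olide F7. Ac2O with 2,4,6-collidine at −40 °C acetylates only the primary hydroxyl and gives (3S,6R)-13-acetoxy-3-hydroxygermacra-1(10)Z,4E,7(11)-trien-12,6-olide F8, and propanoic anhydride, pyridine and DMAP at 0 °C then give 21.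

Step 1 (carbomagnesiation–carboxylation). The risks are sluggish addition of an alkyl Grignard reagent, β-elimination of the adduct to an allenol, and a low carboxylation yield. The fallback builds the same butenolide by carbonylation and cross-coupling; it sets out from 1 and comes back at 6. Br2 in CH2Cl2 at 0 °C adds anti to the alkyne and gives (2E)-2,3-dibromobut-2-ene-1,4-diol F9. PdCl2(PPh3)2 (3 mol%), CO (1 atm), Et3N, THF, 50 °C carbonylates one C–Br bond, and the cis CH2OH traps the acyl group to give 4-bromo-3-(hydroxymethyl)furan-2(5H)-one F10. Isoprene (excess) and 9-borabicyclo[3.3.1]nonane in THF give 9-(3-methylbut-3-en-1-yl)-9-borabicyclo[3.3.1]nonane F11, which is coupled in the same flask with the bromobutenolide (PdCl2(dppf), K3PO4, THF–DMF–water, 50 °C, B-alkyl Suzuki–Miyaura coupling) to give 6.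

**Further compounds**
F1 | step 6 | (2Z,4E,6E)-6-methyl-3-(3-methylbut-3-en-1-yl)-2-[(triisopropylsilyloxy)methyl]deca-2,4,6,9-tetraenoic acid | OC(=O)/C(CO[Si](C(C)C)(C(C)C)C(C)C)=C(CCC(C)=C)\C=C\C(C)=C\CC=C
F2 | step 6 | (2Z,4E)-3-(3-methylbut-3-en-1-yl)-5-[(2S,3S)-2-methyl-3-(prop-2-en-1-yl)oxiran-2-yl]-2-[(triisopropylsilyloxy)methyl]penta-2,4-dienoic acid | C=CC[C@@H]1O[C@@]1(C)/C=C/C(CCC(C)=C)=C(/CO[Si](C(C)C)(C(C)C)C(C)C)C(O)=O
F3 | step 6 | (5R)-5-[(1E,3S)-3-hydroxy-2-methylhexa-1,5-dien-1-yl]-4-(3-methylbut-3-en-1-yl)-3-[(triisopropylsilyloxy)methyl]furan-2(5H)-one | O[C@@H](CC=C)/C(C)=C/[C@H]1OC(=O)C(CO[Si](C(C)C)(C(C)C)C(C)C)=C1CCC(C)=C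
F4 | step 6 | (1E,3S)-2-methyl-1-[(2R)-3-(3-methylbut-3-en-1-yl)-5-oxo-4-[(triisopropylsilyloxy)methyl]-2,5-dihydrofuran-2-yl]hexa-1,5-dien-3-yl propanoate | CCC(=O)O[C@@H](CC=C)/C(C)=C/[C@H]1OC(=O)C(CO[Si](C(C)C)(C(C)C)C(C)C)=C1CCC(C)=C
F5 | step 8 | (1E,3S)-1-[(2R)-4-(hydroxymethyl)-3-(3-methylbut-3-en-1-yl)-5-oxo-2,5-dihydrofuran-2-yl]-2-methylhexa-1,5-dien-3-yl trifluoroacetate | FC(F)(F)C(=O)O[C@@H](CC=C)/C(C)=C/[C@H]1OC(=O)C(CO)=C1CCC(C)=C
F6 | step 8 | (5R)-5-[(1E,3S)-3-hydroxy-2-methylhexa-1,5-dien-1-yl]-3-(hydroxymethyl)-4-(3-methylbut-3-en-1-yl)furan-2(5H)-one | O[C@@H](CC=C)/C(C)=C/[C@H]1OC(=O)C(CO)=C1CCC(C)=C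
F7 | step 8 | (3S,6R)-3,13-dihydroxygermacra-1(10)Z,4E,7(11)-trien-12,6-olide | O[C@H]1C/C=C(/C)CCC2=C(CO)C(=O)O[C@@H]2/C=C/1C
F8 | step 8 | (3S,6R)-13-acetoxy-3-hydroxygermacra-1(10)Z,4E,7(11)-trien-12,6-olide | O[C@H]1C/C=C(/C)CCC2=C(COC(C)=O)C(=O)O[C@@H]2/C=C/1C
F9 | step 1 | (2E)-2,3-dibromobut-2-ene-1,4-diol | OC/C(Br)=C(\Br)CO
F10 | step 1 | 4-bromo-3-(hydroxymethyl)furan-2(5H)-one | OCC1=C(Br)COC1=O
F11 | step 1 | 9-(3-methylbut-3-en-1-yl)-9-borabicyclo[3.3.1]nonane | C=C(C)CCB1C2CCCC1CCC2
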